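**Retrosynthetic overview**

1. Labels follow 9,10-seco-ent-kaurane numbering: lactone C19(=O)–O–C6; ring A = C1–C5, C10; C7 = CH2 link; ring C = C8, C9(=O), C11=C12, C13, C14; ring D adds C15(OAc) and C16=C17.
2. Key step, last C–C bond: a bridging intramolecular aldol (C8 to C15) on a 4,6-disubstituted cyclohexenone keto-enal closes ring D; C13 alone dictates the C8 quaternary bridgehead, and lithium chelation sets C15.
3. C7–C8: α′-alkylation of (R)-4-allylcyclohex-2-enone (ring C, one organocatalytic operation) with the C7 triflate of the lactone/ring A fragment.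
4. Lactone/ring A: Piers methylenecyclohexane annulation on (S)-5-(hydroxymethyl)butenolide; C6 from the chiral pool relays to C5, C4 and C10.
5. Ring order: lactone (bought), ring A, ring C, ring D last. The usual plan, joining a finished bicyclo[3.2.1]octenone to a finished lactone, is deliberately not used.

Assumption: compounds 1, 3, 14 and 15 are bought as catalogue chemicals (3 is otherwise one step from 5-chloropent-1-yne).

Notation: Lac = (1R,3aR,7R,7aS)-3a,7-dimethyl-3-oxo-7-[(triethylsilyl)oxy]octahydro-2-benzofuran-1-yl.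

**Route**

Step 1
Reactants: 1 (S)-5-(hydroxymethyl)furan-2(5H)-one
Product: 2 (S)-5-[(benzyloxy)methyl]furan-2(5H)-one
Conditions: BnOC(=NH)CCl3, TfOH (cat.), CH2Cl2/cyclohexane, 0 °C to rt
Reagents that add atoms: benzyl 2,2,2-trichloroacetimidate, N=C(OCc1ccccc1)C(Cl)(Cl)Cl
Why: Acid-catalysed trichloroacetimidate O-benzylation protects the primary alcohol without base, so the chiral-pool C6 centre is not racemised through the furanolate; no new stereocentre.

Step 2
Reactants: 2 (S)-5-[(benzyloxy)methyl]furan-2(5H)-one; 3 2-bromo-5-chloropent-1-ene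
Product: 6 (4R,5S)-5-[(benzyloxy)methyl]-4-(5-chloropent-1-en-2-yl)oxolan-2-one, via (5-chloropent-1-en-2-yl)magnesium bromide 4 (not isolated), via bromomagnesium lactone enolate 5 (not isolated)
Conditions: 3, Mg, THF, 35 °C; then 2, CuBr·SMe2 (10 mol %), THF, −78 to −40 °C; aq NH4Cl
Reagents that add atoms: none
Why: Copper-catalysed conjugate (1,4-) addition of the Piers-type bifunctional alkenyl Grignard reagent to the butenolide occurs anti to the C6 CH2OBn group, setting C5 trans to C7, while the alkyl chloride stays inert.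

Step 3
Reactants: 6 (4R,5S)-5-[(benzyloxy)methyl]-4-(5-chloropent-1-en-2-yl)oxolan-2-one
Product: 9 (3S,3aS,7aR)-3-[(benzyloxy)methyl]-7a-methyl-4-methylidenehexahydro-2-benzofuran-1(3H)-one, via cis-fused lactone 7 (not isolated), via potassium enolate 8 (not isolated)
Conditions: KN(SiMe3)2 (1.1 equiv), THF, −78 to 0 °C; then KN(SiMe3)2 (1.2 equiv), −78 °C; MeI, −78 to −20 °C
Reagents that add atoms: iodomethane, CI
Why: Piers methylenecyclohexane annulation: 6-exo-tet intramolecular enolate alkylation closes ring A necessarily cis-fused, and the ring-fusion enolate is then methylated on the convex face, setting the C4 quaternary centre with Me-18 cis to H5.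

Step 4
Reactants: 9 (3S,3aS,7aR)-3-[(benzyloxy)methyl]-7a-methyl-4-methylidenehexahydro-2-benzofuran-1(3H)-one
Product: 10 (3S,3aS,4R,7aR)-3-[(benzyloxy)methyl]-4-hydroxy-4,7a-dimethylhexahydro-2-benzofuran-1(3H)-one
Conditions: Mn(dpm)3 (10 mol %), PhSiH3, O2 (1 atm), i-PrOH/CH2Cl2, 0 °C to rt
Reagents that add atoms: dioxygen, O=O
Why: Mukaiyama hydration (hydrogen-atom-transfer Markovnikov hydration): the tertiary C10 radical is expected to be captured by O2 on the convex face, anti to the axial lactone carbonyl carbon C19, giving OH trans to C6 and Me-20 cis to C6.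

Step 5
Reactants: 10 (3S,3aS,4R,7aR)-3-[(benzyloxy)methyl]-4-hydroxy-4,7a-dimethylhexahydro-2-benzofuran-1(3H)-one
Product: 11 (3S,3aS,4R,7aR)-3-[(benzyloxy)methyl]-4,7a-dimethyl-4-[(triethylsilyl)oxy]hexahydro-2-benzofuran-1(3H)-one
Conditions: Et3SiOTf, 2,6-lutidine, CH2Cl2, 0 °C
Reagents that add atoms: triethylsilyl trifluoromethanesulfonate, CC[Si](CC)(CC)OS(=O)(=O)C(F)(F)F
Why: Silylation of the tertiary alcohol with a silyl triflate removes the only acidic proton and blocks 5-exo etherification of O10 onto C7 in the later alkylation; no new stereocentre.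

Step 6
Reactants: 11 (3S,3aS,4R,7aR)-3-[(benzyloxy)methyl]-4,7a-dimethyl-4-[(triethylsilyl)oxy]hexahydro-2-benzofuran-1(3H)-one
Product: 12 (3S,3aS,4R,7aR)-3-(hydroxymethyl)-4,7a-dimethyl-4-[(triethylsilyl)oxy]hexahydro-2-benzofuran-1(3H)-one
Conditions: H2 (1 atm), 10% Pd/C, EtOAc, rt
Reagents that add atoms: none
Why: Catalytic hydrogenolysis of the benzyl ether; no alkene is present at this stage, and the silyl ether and lactone are inert under neutral conditions.

Step 7
Reactants: 12 (3S,3aS,4R,7aR)-3-(hydroxymethyl)-4,7a-dimethyl-4-[(triethylsilyl)oxy]hexahydro-2-benzofuran-1(3H)-one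
Product: 13 [Lac]methyl trifluoromethanesulfonate (C1 of the Lac unit is S here by priority change only)
Conditions: Tf2O, 2,6-lutidine, CH2Cl2, −78 °C; cold work-up, used at once
Reagents that add atoms: trifluoromethanesulfonic anhydride, O=S(=O)(OS(=O)(=O)C(F)(F)F)C(F)(F)F
Why: O-Sulfonylation gives a primary triflate reactive enough for enolate C-alkylation at −78 °C; the β-oxygen disfavours ionisation and no stereocentre is touched.

Step 8
Reactants: 14 pent-4-enal; 15 but-3-en-2-one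
Product: 17 (4R)-4-(prop-2-en-1-yl)cyclohex-2-en-1-one, via Michael adduct 16 (not isolated)
Conditions: (R)-2-[diphenyl(trimethylsilyloxy)methyl]pyrrolidine (5 mol %), ethyl 3,4-dihydroxybenzoate (20 mol %), neat, 4 °C; then LiOH (0.1 equiv), i-PrOH, rt
Reagents that add atoms: none
Why: Organocatalytic enamine Michael addition: the (R)-diarylprolinol silyl ether shields one face of the E-enamine of 14, so but-3-en-2-one adds to the open face and fixes C13 as R; base-mediated intramolecular aldol condensation (Robinson-type closure) then gives the enone without touching that centre.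

Step 9
Reactants: 17 (4R)-4-(prop-2-en-1-yl)cyclohex-2-en-1-one; 13 [Lac]methyl trifluoromethanesulfonate
Product: 19 (4S,6RS)-6-{[Lac]methyl}-4-(prop-2-en-1-yl)cyclohex-2-en-1-one, via lithium dienolate 18 (not isolated)
Conditions: 17 (1.3 equiv), LiN(i-Pr)2, THF, −78 °C; then 13, THF, −78 to −40 °C
Reagents that add atoms: none
Why: Kinetic α′-deprotonation gives the cross-conjugated lithium dienolate, which is C-alkylated by the primary triflate (SN2 enolate alkylation) cold enough that the γ-hydrogen at C13 is never removed; the C8 epimer mixture is irrelevant because C8 is re-enolised in step 12 (the descriptor at C13 changes by priority only).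

Step 10
Reactants: 19 (4S,6RS)-6-{[Lac]methyl}-4-(prop-2-en-1-yl)cyclohex-2-en-1-one
Product: 21 (4R,6RS)-6-{[Lac]methyl}-4-(2-oxoethyl)cyclohex-2-en-1-one, via secondary ozonide 20 (not isolated)
Conditions: O3 (1.0 equiv), CH2Cl2, −78 °C; then PPh3, −78 °C to rt
Reagents that add atoms: ozone, [O-][O+]=O
Why: Ozonolysis: ozone cleaves the electron-rich monosubstituted alkene much faster than the electron-poor enone double bond, unmasking the C15 aldehyde; no stereocentre is affected.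

Step 11
Reactants: 21 (4R,6RS)-6-{[Lac]methyl}-4-(2-oxoethyl)cyclohex-2-en-1-one
Product: 23 (4S,6RS)-6-{[Lac]methyl}-4-(3-oxoprop-1-en-2-yl)cyclohex-2-en-1-one, via Mannich base 22 (not isolated)
Conditions: Me2N=CH2+ I−, Et3N, CH2Cl2, rt
Reagents that add atoms: N,N-dimethylmethyleneiminium iodide (Eschenmoser's salt), C=[N+](C)C.[I-]
Why: Eschenmoser α-methylenation (Mannich reaction, then β-elimination of dimethylamine) installs C17 and turns the enolisable aldehyde into a non-enolisable 2-substituted acrolein; the aldehyde reacts far faster than the ketone and C13 is not deprotonated by Et3N.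

Step 12
Reactants: 23 (4S,6RS)-6-{[Lac]methyl}-4-(3-oxoprop-1-en-2-yl)cyclohex-2-en-1-one
Product: 26 (1S,5R,6R)-5-{[Lac]methyl}-7-methylidene-4-oxobicyclo[3.2.1]oct-2-en-6-yl acetate, via lithium dienolate 24 (not isolated), via lithium aldolate 25 (not isolated)
Conditions: LiN(SiMe3)2 (1.1 equiv), THF (0.01 M), −78 °C; then Ac2O, −78 to 0 °C
Reagents that add atoms: acetic anhydride, CC(=O)OC(C)=O
Why: Key step, bridging intramolecular aldol addition (5-exo-trig): kinetic deprotonation at C8 gives the cross-conjugated lithium dienolate from both C8 epimers, and it can reach the aldehyde only on the face carrying the C13 side chain, so C13 fixes the C8 quaternary bridgehead; the lithium chelate between O9 and O15 (closed Zimmerman–Traxler-type transition state) places O15 syn to C9, and Ac2O traps the aldolate before retro-aldol.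

Step 13
Reactants: 26 (1S,5R,6R)-5-{[Lac]methyl}-7-methylidene-4-oxobicyclo[3.2.1]oct-2-en-6-yl acetate
Product: 27 (1S,5R,6R)-5-{[(1R,3aR,7R,7aS)-7-hydroxy-3a,7-dimethyl-3-oxooctahydro-2-benzofuran-1-yl]methyl}-7-methylidene-4-oxobicyclo[3.2.1]oct-2-en-6-yl acetate (CNP0172716.1)
Conditions: HF·pyridine, THF, 0 °C to rt
Reagents that add atoms: none
Why: Fluoride-mediated desilylation of the tertiary triethylsilyl ether under mildly acidic conditions leaves the allylic acetate, enone and lactone intact and cannot trigger retro-aldol or acetyl migration; no stereocentre is touched.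

**Compound list**

1 | (S)-5-(hydroxymethyl)furan-2(5H)-one | OC[C@H]1OC(=O)C=C1 | starting material
2 | (S)-5-[(benzyloxy)methyl]furan-2(5H)-one | C(OCc1ccccc1)[C@H]2OC(=O)C=C2 | intermediate
3 | 2-bromo-5-chloropent-1-ene | C=C(Br)CCCCl | starting material
4 | (5-chloropent-1-en-2-yl)magnesium bromide | C=C([Mg]Br)CCCCl | intermediate
5 | bromomagnesium (4R,5S)-5-[(benzyloxy)methyl]-4-(5-chloropent-1-en-2-yl)-4,5-dihydrofuran-2-olate | Br[Mg]OC1=C[C@H](C(=C)CCCCl)[C@@H](COCc2ccccc2)O1 | intermediate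
6 | (4R,5S)-5-[(benzyloxy)methyl]-4-(5-chloropent-1-en-2-yl)oxolan-2-one | C(OCc1ccccc1)[C@H]2OC(=O)C[C@@H]2C(=C)CCCCl | intermediate
7 | (3S,3aR,7aR)-3-[(benzyloxy)methyl]-4-methylidenehexahydro-2-benzofuran-1(3H)-one | C(OCc1ccccc1)[C@H]3OC(=O)[C@@H]4CCCC(=C)[C@H]34 | intermediate
8 | potassium (3S,3aS)-3-[(benzyloxy)methyl]-4-methylidene-3,3a,4,5,6,7-hexahydro-2-benzofuran-1-olate | [K]OC1=C2CCCC(=C)[C@@H]2[C@@H](COCc3ccccc3)O1 | intermediate
9 | (3S,3aS,7aR)-3-[(benzyloxy)methyl]-7a-methyl-4-methylidenehexahydro-2-benzofuran-1(3H)-one | C(OCc1ccccc1)[C@H]3OC(=O)[C@]4(C)CCCC(=C)[C@H]34 | intermediate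
10 | (3S,3aS,4R,7aR)-3-[(benzyloxy)methyl]-4-hydroxy-4,7a-dimethylhexahydro-2-benzofuran-1(3H)-one | C(OCc1ccccc1)[C@H]3OC(=O)[C@]4(C)CCC[C@@](C)(O)[C@H]34 | intermediate
11 | (3S,3aS,4R,7aR)-3-[(benzyloxy)methyl]-4,7a-dimethyl-4-[(triethylsilyl)oxy]hexahydro-2-benzofuran-1(3H)-one | C(OCc1ccccc1)[C@H]3OC(=O)[C@]4(C)CCC[C@@](C)(O[Si](CC)(CC)CC)[C@H]34 | intermediate
12 | (3S,3aS,4R,7aR)-3-(hydroxymethyl)-4,7a-dimethyl-4-[(triethylsilyl)oxy]hexahydro-2-benzofuran-1(3H)-one | OC[C@H]3OC(=O)[C@]4(C)CCC[C@@](C)(O[Si](CC)(CC)CC)[C@H]34 | intermediate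
13 | [(1S,3aR,7R,7aS)-3a,7-dimethyl-3-oxo-7-[(triethylsilyl)oxy]octahydro-2-benzofuran-1-yl]methyl trifluoromethanesulfonate | FC(F)(F)S(=O)(=O)OC[C@H]3OC(=O)[C@]4(C)CCC[C@@](C)(O[Si](CC)(CC)CC)[C@H]34 | intermediate
14 | pent-4-enal | C=CCCC=O | starting material
15 | but-3-en-2-one | CC(=O)C=C | starting material
16 | (2R)-5-oxo-2-(prop-2-en-1-yl)hexanal | O=C[C@@H](CC=C)CCC(C)=O | intermediate
17 | (4R)-4-(prop-2-en-1-yl)cyclohex-2-en-1-one | O=C1C=C[C@@H](CC=C)CC1 | intermediate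
18 | lithium (4S)-4-(prop-2-en-1-yl)cyclohexa-1,5-dien-1-olate | [Li]OC1=CC[C@H](CC=C)C=C1 | intermediate
19 | (4S,6RS)-6-{[(1R,3aR,7R,7aS)-3a,7-dimethyl-3-oxo-7-[(triethylsilyl)oxy]octahydro-2-benzofuran-1-yl]methyl}-4-(prop-2-en-1-yl)cyclohex-2-en-1-one | O=C1C=C[C@@H](CC=C)CC1C[C@H]3OC(=O)[C@]4(C)CCC[C@@](C)(O[Si](CC)(CC)CC)[C@H]34 | intermediate
20 | (4R,6RS)-6-{[(1R,3aR,7R,7aS)-3a,7-dimethyl-3-oxo-7-[(triethylsilyl)oxy]octahydro-2-benzofuran-1-yl]methyl}-4-[(1,2,4-trioxolan-3-yl)methyl]cyclohex-2-en-1-one | O=C1C=C[C@@H](CC2OCOO2)CC1C[C@H]3OC(=O)[C@]4(C)CCC[C@@](C)(O[Si](CC)(CC)CC)[C@H]34 | intermediate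
21 | (4R,6RS)-6-{[(1R,3aR,7R,7aS)-3a,7-dimethyl-3-oxo-7-[(triethylsilyl)oxy]octahydro-2-benzofuran-1-yl]methyl}-4-(2-oxoethyl)cyclohex-2-en-1-one | O=C1C=C[C@@H](CC=O)CC1C[C@H]3OC(=O)[C@]4(C)CCC[C@@](C)(O[Si](CC)(CC)CC)[C@H]34 | intermediate
22 | (4S,6RS)-4-[3-(dimethylamino)-1-oxopropan-2-yl]-6-{[(1R,3aR,7R,7aS)-3a,7-dimethyl-3-oxo-7-[(triethylsilyl)oxy]octahydro-2-benzofuran-1-yl]methyl}cyclohex-2-en-1-one | O=C1C=C[C@@H](C(CN(C)C)C=O)CC1C[C@H]3OC(=O)[C@]4(C)CCC[C@@](C)(O[Si](CC)(CC)CC)[C@H]34 | intermediate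
23 | (4S,6RS)-6-{[(1R,3aR,7R,7aS)-3a,7-dimethyl-3-oxo-7-[(triethylsilyl)oxy]octahydro-2-benzofuran-1-yl]methyl}-4-(3-oxoprop-1-en-2-yl)cyclohex-2-en-1-one | O=C1C=C[C@@H](C(=C)C=O)CC1C[C@H]3OC(=O)[C@]4(C)CCC[C@@](C)(O[Si](CC)(CC)CC)[C@H]34 | intermediate
24 | lithium (4S)-2-{[(1R,3aR,7R,7aS)-3a,7-dimethyl-3-oxo-7-[(triethylsilyl)oxy]octahydro-2-benzofuran-1-yl]methyl}-4-(3-oxoprop-1-en-2-yl)cyclohexa-1,5-dien-1-olate | [Li]OC1=C(C[C@H]3OC(=O)[C@]4(C)CCC[C@@](C)(O[Si](CC)(CC)CC)[C@H]34)C[C@H](C(=C)C=O)C=C1 | intermediate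
25 | lithium (1S,5R,6R)-5-{[(1R,3aR,7R,7aS)-3a,7-dimethyl-3-oxo-7-[(triethylsilyl)oxy]octahydro-2-benzofuran-1-yl]methyl}-7-methylidene-4-oxobicyclo[3.2.1]oct-2-en-6-olate | C=C1[C@@H]2C=CC(=O)[C@@](C[C@H]3OC(=O)[C@]4(C)CCC[C@@](C)(O[Si](CC)(CC)CC)[C@H]34)(C2)[C@@H]1O[Li] | intermediate
26 | (1S,5R,6R)-5-{[(1R,3aR,7R,7aS)-3a,7-dimethyl-3-oxo-7-[(triethylsilyl)oxy]octahydro-2-benzofuran-1-yl]methyl}-7-methylidene-4-oxobicyclo[3.2.1]oct-2-en-6-yl acetate | C=C1[C@@H]2C=CC(=O)[C@@](C[C@H]3OC(=O)[C@]4(C)CCC[C@@](C)(O[Si](CC)(CC)CC)[C@H]34)(C2)[C@@H]1OC(C)=O | intermediate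
27 | (1S,5R,6R)-5-{[(1R,3aR,7R,7aS)-7-hydroxy-3a,7-dimethyl-3-oxooctahydro-2-benzofuran-1-yl]methyl}-7-methylidene-4-oxobicyclo[3.2.1]oct-2-en-6-yl acetate | C=C1[C@@H]2C=CC(=O)[C@@](C[C@H]3OC(=O)[C@]4(C)CCC[C@@](C)(O)[C@H]34)(C2)[C@@H]1OC(C)=O | target

**Step count**

Total: 13 steps. Longest linear sequence: 12 steps (steps 1–7, then 9–13); step 8 makes the second fragment.

**Three steps most likely to fail, with fallbacks**

Step 12 (bridging aldol). The risks are competing deprotonation at the doubly vinylogous C13–H, which would scramble the stereocentre that controls the whole bicycle, and retro-aldol before acetylation. The fallback makes the C8 enolate by reduction instead of deprotonation; it sets out from 19 and comes back at 26. Compound 19 is enolised (LiN(i-Pr)2, THF, −78 °C) and oxidised with dibenzoyl peroxide to the α′-benzoyloxy ketone (5S)-1-{[(1R,3aR,7R,7aS)-3a,7-dimethyl-3-oxo-7-[(triethylsilyl)oxy]octahydro-2-benzofuran-1-yl]methyl}-2-oxo-5-(prop-2-en-1-yl)cyclohex-3-en-1-yl benzoate F4. Ozonolysis as in step 10 gives the aldehyde (5R)-1-{[(1R,3aR,7R,7aS)-3a,7-dimethyl-3-oxo-7-[(triethylsilyl)oxy]octahydro-2-benzofuran-1-yl]methyl}-2-oxo-5-(2-oxoethyl)cyclohex-3-en-1-yl benzoate F5. Eschenmoser methylenation as in step 11 gives the enal (5S)-1-{[(1R,3aR,7R,7aS)-3a,7-dimethyl-3-oxo-7-[(triethylsilyl)oxy]octahydro-2-benzofuran-1-yl]methyl}-2-oxo-5-(3-oxoprop-1-en-2-yl)cyclohex-3-en-1-yl benzoate F6. SmI2 (2.2 equiv, THF, −78 °C) then cleaves the C8–O bond to the trivalent samarium enolate regiospecifically and without base (Reformatsky-type aldol). This enolate closes onto the aldehyde through the same chelate, and an Ac2O quench delivers 26.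

Step 9 (alkylation). The triflate is primary but β-branched and β-oxygenated, so O-alkylation, elimination or enolate equilibration may win. The fallback forms C6–C7 by radical addition instead of C7–C8 by SN2; it sets out from 12 and 17 and comes back at 19. Alcohol 12 is oxidised (TEMPO, PhI(OAc)2, MeCN/H2O) to (1S,3aR,7R,7aS)-3a,7-dimethyl-3-oxo-7-[(triethylsilyl)oxy]octahydro-2-benzofuran-1-carboxylic acid F2. Enone 17 is methylenated at C8 (paraformaldehyde, N-methylanilinium trifluoroacetate, THF, reflux) to (4S)-6-methylidene-4-(prop-2-en-1-yl)cyclohex-2-en-1-one F3, used at once. Photoredox decarboxylative Giese addition ([Ir(dF(CF3)ppy)2(dtbbpy)]PF6 1 mol %, K2HPO4, DMF, blue light) generates the C6 radical inside the cis-fused lactone. This radical adds to the exocyclic CH2 of F3 on the convex face, anti to C10, which re-creates C6 with the required configuration and gives 19 after reduction and protonation at C8.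

Step 4 (hydration). The facial selectivity of O2 capture at the C10 radical is the least certain stereochemical call; the wrong face gives the C10 epimer. The fallback delivers carbon instead of oxygen to C10; it sets out from 9 and comes back at 10. Ozonolysis of 9 (O3, CH2Cl2, −78 °C; PPh3) gives the ketone (3S,3aS,7aR)-3-[(benzyloxy)methyl]-7a-methyltetrahydro-2-benzofuran-1,4(3H,3aH)-dione F1. MeMgBr (THF, −78 °C, with CeCl3 if enolisation competes) then adds chemoselectively to the ketone. A methyl nucleophile uses the same open face that O2 would use, so this sequence gives the opposite C10 epimer to the hydration; if hydration puts OH on the wrong face, this sequence gives 10.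

Further compounds
F1 | step 4 | (3S,3aS,7aR)-3-[(benzyloxy)methyl]-7a-methyltetrahydro-2-benzofuran-1,4(3H,3aH)-dione | C(OCc1ccccc1)[C@H]3OC(=O)[C@]4(C)CCCC(=O)[C@H]34
F2 | step 9 | (1S,3aR,7R,7aS)-3a,7-dimethyl-3-oxo-7-[(triethylsilyl)oxy]octahydro-2-benzofuran-1-carboxylic acid | OC(=O)[C@H]3OC(=O)[C@]4(C)CCC[C@@](C)(O[Si](CC)(CC)CC)[C@H]34
F3 | step 9 | (4S)-6-methylidene-4-(prop-2-en-1-yl)cyclohex-2-en-1-one | O=C1C=C[C@@H](CC=C)CC1=C
F4 | step 12 | (5S)-1-{[(1R,3aR,7R,7aS)-3a,7-dimethyl-3-oxo-7-[(triethylsilyl)oxy]octahydro-2-benzofuran-1-yl]methyl}-2-oxo-5-(prop-2-en-1-yl)cyclohex-3-en-1-yl benzoate | O=C1C=C[C@@H](CC=C)CC1(OC(=O)c2ccccc2)C[C@H]3OC(=O)[C@]4(C)CCC[C@@](C)(O[Si](CC)(CC)CC)[C@H]34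
F5 | step 12 | (5R)-1-{[(1R,3aR,7R,7aS)-3a,7-dimethyl-3-oxo-7-[(triethylsilyl)oxy]octahydro-2-benzofuran-1-yl]methyl}-2-oxo-5-(2-oxoethyl)cyclohex-3-en-1-yl benzoate | O=C1C=C[C@@H](CC=O)CC1(OC(=O)c2ccccc2)C[C@H]3OC(=O)[C@]4(C)CCC[C@@](C)(O[Si](CC)(CC)CC)[C@H]34
F6 | step 12 | (5S)-1-{[(1R,3aR,7R,7aS)-3a,7-dimethyl-3-oxo-7-[(triethylsilyl)oxy]octahydro-2-benzofuran-1-yl]methyl}-2-oxo-5-(3-oxoprop-1-en-2-yl)cyclohex-3-en-1-yl benzoate | O=C1C=C[C@@H](C(=C)C=O)CC1(OC(=O)c2ccccc2)C[C@H]3OC(=O)[C@]4(C)CCC[C@@](C)(O[Si](CC)(CC)CC)[C@H]34
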